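**Plan**
- Retrosynthesis: after removal of two benzyl ethers, ring A is cut in one operation at C1–C6, C5–C6, C3–C4 and C2–C3. This leaves an acyclic α-diazo enone (C3, C2, C1, C6 with their three carbon substituents) and methoxyacetylene (C4–H, C5–OMe).
- Enabling feature: ring A is a pentasubstituted 3-methoxyphenol (C1 CH2CH2 bridge, C2 and C6 benzyl groups, C3 OH, C4 H, C5 OMe). This is the output pattern of a vinylketene–alkoxyacetylene benzannulation, with the OH coming from the ketene carbonyl.
- The diazo enone is cut further at the diazo group (diazo transfer), at the C=C bond (Horner–Wadsworth–Emmons) and at the ketone–Cα bond (phosphonate acylation), giving three arylalkyl building blocks.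
- Forward: the chain is joined first (phosphonate + ester, then olefination with an arylacetaldehyde, then diazo transfer). Ring A, the only ring formed, arises last by a light-then-heat cascade, and hydrogenolysis frees the two phenols.
- Stereochemistry: the target has no stereocentre. The one stereochemical element of the route, the E geometry of the enone, is set in the olefination and consumed on aromatisation.

Key step: step 10

Remark: the target is achiral, so the requirement of a single stereoisomer is met by constitution alone. Ring A is numbered as in the bibenzyl name (C1 carries the CH2CH2 bridge).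

**Route**

Step 1
Reactants: 1 3-(3-methoxyphenyl)propan-1-ol
Product: 2 1-(3-bromopropyl)-3-methoxybenzene
Conditions: CBr4, PPh3, CH2Cl2, 0 °C → rt
Reagents that add atoms: carbon tetrabromide, BrC(Br)(Br)Br
Why: Appel reaction, in which the primary alcohol is activated as an alkoxyphosphonium ion and displaced by bromide (SN2) under neutral conditions that leave the aryl methyl ether alone.

Step 2
Reactants: 2 1-(3-bromopropyl)-3-methoxybenzene
Product: 3 diethyl [3-(3-methoxyphenyl)propyl]phosphonate
Conditions: P(OEt)3 (neat, excess), 150 °C, EtBr distilled off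
Reagents that add atoms: triethyl phosphite, CCOP(OCC)OCC
Why: Michaelis–Arbuzov reaction, in which the phosphite attacks the unhindered primary bromide and bromide dealkylates the phosphonium salt to the phosphonate.

Step 3
Reactants: 4 methyl 3-(4-hydroxyphenyl)propanoate
Product: 5 methyl 3-[4-(benzyloxy)phenyl]propanoate
Conditions: BnBr, K2CO3, acetone, reflux
Reagents that add atoms: benzyl bromide, BrCc1ccccc1
Why: Williamson ether synthesis, in which the phenoxide formed by K2CO3 is benzylated while the methyl ester is inert in acetone.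

Step 4
Reactants: 3 diethyl [3-(3-methoxyphenyl)propyl]phosphonate; 5 methyl 3-[4-(benzyloxy)phenyl]propanoate
Product: 6 diethyl {1-[4-(benzyloxy)phenyl]-6-(3-methoxyphenyl)-3-oxohexan-4-yl}phosphonate (racemic)
Conditions: 3 (2.1 equiv), n-BuLi (2.0 equiv), THF, −78 °C; then 5 (1.0 equiv), −78 → 0 °C; aq NH4Cl
Reagents that add atoms: none
Why: Claisen-type acylation of an α-lithio alkylphosphonate by an ester, in which the second equivalent of carbanion deprotonates the β-ketophosphonate as it forms and so protects the new ketone from further addition.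

Step 5
Reactants: 7 2-(4-hydroxyphenyl)ethanol
Product: 8 2-[4-(benzyloxy)phenyl]ethanol
Conditions: BnBr (1.05 equiv), K2CO3, acetone, reflux
Reagents that add atoms: benzyl bromide, BrCc1ccccc1
Why: chemoselective Williamson etherification, since K2CO3 deprotonates only the phenol and the primary alcohol stays free.

Step 6
Reactants: 8 2-[4-(benzyloxy)phenyl]ethanol
Product: 9 [4-(benzyloxy)phenyl]acetaldehyde
Conditions: Dess–Martin periodinane, CH2Cl2, 0 °C → rt; Na2S2O3/NaHCO3 work-up; used at once
Reagents that add atoms: none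
Why: Dess–Martin oxidation stops at the aldehyde under nearly neutral conditions, which spares the enolisable arylacetaldehyde from aldol chemistry.

Step 7
Reactants: 6 diethyl {1-[4-(benzyloxy)phenyl]-6-(3-methoxyphenyl)-3-oxohexan-4-yl}phosphonate; 9 [4-(benzyloxy)phenyl]acetaldehyde
Product: 10 (E)-1,6-bis[4-(benzyloxy)phenyl]-4-[2-(3-methoxyphenyl)ethyl]hex-4-en-3-one
Conditions: activated Ba(OH)2 (0.8 equiv), THF, rt; then 9, THF/H2O 40:1, 0 °C → rt
Reagents that add atoms: none
Why: Horner–Wadsworth–Emmons olefination under mild barium hydroxide conditions, in which the stabilised anion of the α-substituted β-ketophosphonate adds reversibly to the aldehyde and elimination of diethyl phosphate from the less crowded adduct places the CH2Ar group trans to the acyl group (E), while the weak heterogeneous base limits enolisation of the aldehyde and migration of the new double bond.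

Step 8
Reactants: 10 (E)-1,6-bis[4-(benzyloxy)phenyl]-4-[2-(3-methoxyphenyl)ethyl]hex-4-en-3-one
Product: 12 (E)-1,6-bis[4-(benzyloxy)phenyl]-2-diazo-4-[2-(3-methoxyphenyl)ethyl]hex-4-en-3-one, via trifluoroacetyl diketone 11 (not isolated)
Conditions: LiHMDS, THF, −78 °C; CF3CO2CH2CF3, −78 °C; dilute HCl wash; then MsN3, Et3N, H2O (1 equiv), MeCN, rt
Reagents that add atoms: methanesulfonyl azide, CS(=O)(=O)N=[N+]=[N-]
Why: detrifluoroacetylative (Regitz-type deacylative) diazo transfer, in which kinetic deprotonation at −78 °C occurs at the α′-CH2 (C2) of the enone, Claisen trifluoroacetylation activates exactly that carbon, and mesyl azide with Et3N delivers N2 while the trifluoroacetyl group leaves as N-mesyl trifluoroacetamide, conditions that do not touch the E double bond or the benzyl ethers.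

Step 9
Reactants: 13 chloroacetaldehyde dimethyl acetal (2-chloro-1,1-dimethoxyethane)
Product: 15 methoxyacetylene, via sodium methoxyacetylide 14 (not isolated)
Conditions: NaNH2 (3.2 equiv), liq. NH3, −33 °C; NH3 evaporated; sat. aq NaCl, −20 °C; distilled into a −78 °C trap and kept as a cold solution in ClCH2CH2Cl
Reagents that add atoms: none
Why: base-induced double elimination, in which sodium amide removes methanol and HCl from the chloroacetal and deprotonates the alkyne as it forms, the standard preparation of alkoxyacetylenes from chloroacetaldehyde acetals, and cold hydrolysis of the acetylide then frees the volatile alkyne.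

Step 10
Reactants: 12 (E)-1,6-bis[4-(benzyloxy)phenyl]-2-diazo-4-[2-(3-methoxyphenyl)ethyl]hex-4-en-3-one; 15 methoxyacetylene
Product: 20 2,4-bis[4-(benzyloxy)benzyl]-5-methoxy-3-[2-(3-methoxyphenyl)ethyl]phenol, via vinylketene 16 (not isolated), via alkenylcyclobutenone 17 (not isolated), via dienylketene 18 (not isolated), via cyclohexadienone 19 (not isolated)
Conditions: 15 (4 equiv), ClCH2CH2Cl, degassed, sealed Pyrex tube, hν (350 nm), 10 °C; then 80 °C in the dark
Reagents that add atoms: none
Why: Light at 350 nm, absorbed only by the diazo ketone, expels N2 and the alkenyl group shifts from the carbonyl carbon to the diazo carbon (photo-Wolff rearrangement, forming C1–C6) to give vinylketene 16. The electrophilic ketene carbon is attacked by the nucleophilic CH terminus of the ynol ether and the [2+2] cycloaddition is completed between the C(OMe) terminus and the former diazo carbon (C3–C4 and C5–C6), giving the 3-methoxy-4-alkenylcyclobutenone 17. Heating opens 17 by a reversible 4π-electrocyclic cleavage to dienylketene 18, and ring A then closes as a six-membered carbocycle by thermal disrotatory 6π-electrocyclisation between the ketene carbon and the CH terminus of the alkene (C2–C3), after which dienone 19 enolises to the phenol whose hydroxyl is the former ketene oxygen. The closest known reaction type is the Danheiser photochemical benzannulation of α-diazo α′,β′-unsaturated ketones with alkoxy- and siloxyacetylenes, which gives resorcinol monoethers by the same substitution logic. The step needs one regiochemistry in the cycloaddition, secured by the polarity of methoxyacetylene (H ends at C4, OMe at C5), and a ketene that survives until it is trapped, secured by the E alkene, which holds the benzylic CH2 of the future C2 substituent away from the ketene (no 1,5-hydrogen shift) and turns the small H inward for the ring closure. No stereocentre survives, since the quaternary carbon of 17 and the sp3 carbon of 19 are both lost on aromatisation.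

Step 11
Reactants: 20 2,4-bis[4-(benzyloxy)benzyl]-5-methoxy-3-[2-(3-methoxyphenyl)ethyl]phenol
Product: 21 2,4-bis(4-hydroxybenzyl)-5-methoxy-3-[2-(3-methoxyphenyl)ethyl]phenol (the target)
Conditions: H2 (1 atm), 10% Pd/C, EtOAc/MeOH, rt
Reagents that add atoms: none
Why: catalytic hydrogenolysis of the two benzyl aryl ethers, under which the aryl methyl ethers, the free phenol and the diarylmethane and bibenzyl C–C bonds are inert.

**Compound list**

1 | 3-(3-methoxyphenyl)propan-1-ol | COc1cccc(CCCO)c1 | starting material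
2 | 1-(3-bromopropyl)-3-methoxybenzene | COc1cccc(CCCBr)c1 | intermediate
3 | diethyl [3-(3-methoxyphenyl)propyl]phosphonate | CCOP(=O)(CCCc1cccc(OC)c1)OCC | intermediate
4 | methyl 3-(4-hydroxyphenyl)propanoate | COC(=O)CCc1ccc(O)cc1 | starting material
5 | methyl 3-[4-(benzyloxy)phenyl]propanoate | COC(=O)CCc1ccc(OCc2ccccc2)cc1 | intermediate
6 | diethyl {1-[4-(benzyloxy)phenyl]-6-(3-methoxyphenyl)-3-oxohexan-4-yl}phosphonate (racemic) | CCOP(=O)(OCC)C(CCc1cccc(OC)c1)C(=O)CCc1ccc(OCc2ccccc2)cc1 | intermediate
7 | 2-(4-hydroxyphenyl)ethanol | OCCc1ccc(O)cc1 | starting material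
8 | 2-[4-(benzyloxy)phenyl]ethanol | OCCc1ccc(OCc2ccccc2)cc1 | intermediate
9 | [4-(benzyloxy)phenyl]acetaldehyde | O=CCc1ccc(OCc2ccccc2)cc1 | intermediate
10 | (E)-1,6-bis[4-(benzyloxy)phenyl]-4-[2-(3-methoxyphenyl)ethyl]hex-4-en-3-one | COc1cccc(CC/C(C(=O)CCc2ccc(OCc3ccccc3)cc2)=C\Cc2ccc(OCc3ccccc3)cc2)c1 | intermediate
11 | (E)-3-[4-(benzyloxy)benzyl]-7-[4-(benzyloxy)phenyl]-1,1,1-trifluoro-5-[2-(3-methoxyphenyl)ethyl]hept-5-ene-2,4-dione (racemic, drawn as the diketone) | COc1cccc(CC/C(C(=O)C(Cc2ccc(OCc3ccccc3)cc2)C(=O)C(F)(F)F)=C\Cc2ccc(OCc3ccccc3)cc2)c1 | intermediate (not isolated)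
12 | (E)-1,6-bis[4-(benzyloxy)phenyl]-2-diazo-4-[2-(3-methoxyphenyl)ethyl]hex-4-en-3-one | COc1cccc(CC/C(C(=O)C(=[N+]=[N-])Cc2ccc(OCc3ccccc3)cc2)=C\Cc2ccc(OCc3ccccc3)cc2)c1 | intermediate
13 | chloroacetaldehyde dimethyl acetal | COC(CCl)OC | starting material
14 | sodium methoxyacetylide | COC#[C-].[Na+] | intermediate (not isolated)
15 | methoxyacetylene | COC#C | intermediate
16 | (E)-2-[4-(benzyloxy)benzyl]-5-[4-(benzyloxy)phenyl]-3-[2-(3-methoxyphenyl)ethyl]penta-1,3-dien-1-one (vinylketene) | COc1cccc(CC/C(C(=C=O)Cc2ccc(OCc3ccccc3)cc2)=C\Cc2ccc(OCc3ccccc3)cc2)c1 | intermediate (not isolated)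
17 | 4-[4-(benzyloxy)benzyl]-4-[(2E)-1-[4-(benzyloxy)phenyl]-5-(3-methoxyphenyl)pent-2-en-3-yl]-3-methoxycyclobut-2-en-1-one (racemic) | COC1=CC(=O)C1(Cc1ccc(OCc2ccccc2)cc1)/C(CCc1cccc(OC)c1)=C/Cc1ccc(OCc2ccccc2)cc1 | intermediate (not isolated)
18 | (3E,5E)-4-[4-(benzyloxy)benzyl]-7-[4-(benzyloxy)phenyl]-3-methoxy-5-[2-(3-methoxyphenyl)ethyl]hepta-1,3,5-trien-1-one (dienylketene, ketenyl and alkenyl groups cis across C3=C4) | O=C=C/C(OC)=C(Cc1ccc(OCc2ccccc2)cc1)\C(CCc1cccc(OC)c1)=C\Cc1ccc(OCc2ccccc2)cc1 | intermediate (not isolated)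
19 | 4,6-bis[4-(benzyloxy)benzyl]-3-methoxy-5-[2-(3-methoxyphenyl)ethyl]cyclohexa-2,4-dien-1-one (racemic) | COC1=CC(=O)C(Cc2ccc(OCc3ccccc3)cc2)C(CCc2cccc(OC)c2)=C1Cc1ccc(OCc2ccccc2)cc1 | intermediate (not isolated)
20 | 2,4-bis[4-(benzyloxy)benzyl]-5-methoxy-3-[2-(3-methoxyphenyl)ethyl]phenol | COc1cccc(CCc2c(Cc3ccc(OCc4ccccc4)cc3)c(O)cc(OC)c2Cc2ccc(OCc3ccccc3)cc2)c1 | intermediate
21 | 2,4-bis(4-hydroxybenzyl)-5-methoxy-3-[2-(3-methoxyphenyl)ethyl]phenol (achiral) | COc1cccc(CCc2c(Cc3ccc(O)cc3)c(O)cc(OC)c2Cc2ccc(O)cc2)c1 | target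

**Count and risks**

Total steps: 11. Longest linear sequence: 7 steps (1, 2, 4, 7, 8, 10, 11).

Steps most likely to fail:

1. Step 10. After loss of N2, a 1,2-hydrogen shift from the benzylic CH2 on the diazo carbon may overtake the Wolff shift, because a fully substituted acyclic diazo enone may not populate the conformer that rearranges in concert. Light may also isomerise the enone to the Z form, and the crowded ketene may dimerise before the volatile alkyne captures it. The fallback sets out from 3 and 9 and returns at 20; it takes the C6 benzyl group out of the photochemical step and adds it afterwards. Lithiated 3 is acylated with N-methoxy-N-methylacetamide to diethyl [5-(3-methoxyphenyl)-2-oxopentan-3-yl]phosphonate F1. Ba(OH)2-mediated olefination with 9 gives (E)-5-[4-(benzyloxy)phenyl]-3-[2-(3-methoxyphenyl)ethyl]pent-3-en-2-one F2. Trifluoroacetylation (LiHMDS, CF3CO2CH2CF3) gives (E)-7-[4-(benzyloxy)phenyl]-1,1,1-trifluoro-5-[2-(3-methoxyphenyl)ethyl]hept-5-ene-2,4-dione F3, and diazo transfer (MsN3, Et3N) gives (E)-5-[4-(benzyloxy)phenyl]-1-diazo-3-[2-(3-methoxyphenyl)ethyl]pent-3-en-2-one F4. This diazomethyl ketone belongs to the best-tested substrate class of the benzannulation and has no hydrogen next to the carbene carbon. Irradiation with 15 and heating, as in step 10, should give 2-[4-(benzyloxy)benzyl]-5-methoxy-3-[2-(3-methoxyphenyl)ethyl]phenol F5. NBS (CH2Cl2, −78 °C) should brominate para to the hydroxyl, the position para to the methoxy group being blocked, to give 2-[4-(benzyloxy)benzyl]-4-bromo-5-methoxy-3-[2-(3-methoxyphenyl)ethyl]phenol F6. Negishi coupling (Pd(OAc)2, SPhos, THF) with [4-(benzyloxy)benzyl]zinc chloride F7, made from 4-(benzyloxy)benzyl chloride, zinc dust and LiCl, then gives 20.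

2. Step 8. LiHMDS may remove a proton from the benzylic, allylic C6 in place of C2, so that an extended enolate forms, the trifluoroacetyl group lands on the wrong carbon and the C4=C5 bond drifts into conjugation with the aryl ring. The fallback sets out from 3 and 9 and returns at 12; it brings the nitrogen in already bonded to C2, as the amino group of tyrosine. Purchased methyl N-(tert-butoxycarbonyl)-O-benzyl-L-tyrosinate is treated with lithiated 3 (3 equiv, THF, −78 °C) to give diethyl {(5S)-6-[4-(benzyloxy)phenyl]-5-[(tert-butoxycarbonyl)amino]-1-(3-methoxyphenyl)-4-oxohexan-3-yl}phosphonate F8. Ba(OH)2 olefination with 9 gives tert-butyl {(2S,4E)-1,6-bis[4-(benzyloxy)phenyl]-4-[2-(3-methoxyphenyl)ethyl]-3-oxohex-4-en-2-yl}carbamate F9. HCl in dioxane removes the Boc group to give (2S,4E)-2-amino-1,6-bis[4-(benzyloxy)phenyl]-4-[2-(3-methoxyphenyl)ethyl]hex-4-en-3-one hydrochloride F10. Diazotisation (NaNO2, aqueous acetate buffer/CH2Cl2, 0 °C) then gives 12, because the acyl-substituted diazonium ion loses the C2 proton. The configuration at C2 is of no consequence and disappears at this point.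

3. Step 7. Under base the arylacetaldehyde may enolise and self-condense faster than the hindered α-substituted phosphonate anion adds, and the product may lose E purity or let its double bond drift towards the aryl ring. The fallback sets out from 2, 5 and 9 and returns at 10; it is a base-free Wittig reaction of a stabilised acyl ylide. 2 and PPh3 (toluene, reflux) give [3-(3-methoxyphenyl)propyl]triphenylphosphonium bromide F11. Its ylide (n-BuLi, THF, 2 equiv) is acylated by 5 to the stabilised ylide 1-[4-(benzyloxy)phenyl]-6-(3-methoxyphenyl)-4-(triphenyl-λ5-phosphanylidene)hexan-3-one F12. Heating F12 with 9 in toluene, with no base present, should give 10 with the E preference usual for stabilised ylides.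

**Further compounds**

F1 | step 10 | diethyl [5-(3-methoxyphenyl)-2-oxopentan-3-yl]phosphonate | CCOP(=O)(OCC)C(CCc1cccc(OC)c1)C(C)=O
F2 | step 10 | (E)-5-[4-(benzyloxy)phenyl]-3-[2-(3-methoxyphenyl)ethyl]pent-3-en-2-one | COc1cccc(CC/C(C(C)=O)=C\Cc2ccc(OCc3ccccc3)cc2)c1
F3 | step 10 | (E)-7-[4-(benzyloxy)phenyl]-1,1,1-trifluoro-5-[2-(3-methoxyphenyl)ethyl]hept-5-ene-2,4-dione | COc1cccc(CC/C(C(=O)CC(=O)C(F)(F)F)=C\Cc2ccc(OCc3ccccc3)cc2)c1
F4 | step 10 | (E)-5-[4-(benzyloxy)phenyl]-1-diazo-3-[2-(3-methoxyphenyl)ethyl]pent-3-en-2-one | COc1cccc(CC/C(C(=O)C=[N+]=[N-])=C\Cc2ccc(OCc3ccccc3)cc2)c1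
F5 | step 10 | 2-[4-(benzyloxy)benzyl]-5-methoxy-3-[2-(3-methoxyphenyl)ethyl]phenol | COc1cccc(CCc2cc(OC)cc(O)c2Cc2ccc(OCc3ccccc3)cc2)c1
F6 | step 10 | 2-[4-(benzyloxy)benzyl]-4-bromo-5-methoxy-3-[2-(3-methoxyphenyl)ethyl]phenol | COc1cccc(CCc2c(Br)c(OC)cc(O)c2Cc2ccc(OCc3ccccc3)cc2)c1
F7 | step 10 | [4-(benzyloxy)benzyl]zinc chloride | Cl[Zn]Cc1ccc(OCc2ccccc2)cc1
F8 | step 8 | diethyl {(5S)-6-[4-(benzyloxy)phenyl]-5-[(tert-butoxycarbonyl)amino]-1-(3-methoxyphenyl)-4-oxohexan-3-yl}phosphonate | CCOP(=O)(OCC)C(CCc1cccc(OC)c1)C(=O)[C@H](Cc1ccc(OCc2ccccc2)cc1)NC(=O)OC(C)(C)C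
F9 | step 8 | tert-butyl {(2S,4E)-1,6-bis[4-(benzyloxy)phenyl]-4-[2-(3-methoxyphenyl)ethyl]-3-oxohex-4-en-2-yl}carbamate | COc1cccc(CC/C(C(=O)[C@H](Cc2ccc(OCc3ccccc3)cc2)NC(=O)OC(C)(C)C)=C\Cc2ccc(OCc3ccccc3)cc2)c1
F10 | step 8 | (2S,4E)-2-amino-1,6-bis[4-(benzyloxy)phenyl]-4-[2-(3-methoxyphenyl)ethyl]hex-4-en-3-one hydrochloride | COc1cccc(CC/C(C(=O)[C@H](Cc2ccc(OCc3ccccc3)cc2)N)=C\Cc2ccc(OCc3ccccc3)cc2)c1.Cl
F11 | step 7 | [3-(3-methoxyphenyl)propyl]triphenylphosphonium bromide | COc1cccc(CCC[P+](c2ccccc2)(c2ccccc2)c2ccccc2)c1.[Br-]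
F12 | step 7 | 1-[4-(benzyloxy)phenyl]-6-(3-methoxyphenyl)-4-(triphenyl-λ5-phosphanylidene)hexan-3-one | COc1cccc(CCC(C(=O)CCc2ccc(OCc3ccccc3)cc2)=P(c2ccccc2)(c2ccccc2)c2ccccc2)c1
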